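The numbers of this flask are invented; the result is computed.

The coupling rate is first order in what is left of the second intermediate after it pairs with itself, so I follow that leftover. Held level, it makes coupling pseudo-first-order for the open intermediate.

substrate 2.0 mM; partner 0.900 equiv; capture agent 0.100 mM; time 1.0 min

    open intermediate + second intermediate → target (k1 = 19.5 /M/s)
    partner → second intermediate (k2 = 0.162 /s)
    target ⇌ isomer of the product (K3 = 2.1, k3 = 0.0618 /s)
    2 second intermediate → homo product (k4 = 7.98 /M/s)
    substrate ⇌ open intermediate (K5 = 0.204, k5 = 0.0379 /s)
    open intermediate + capture agent → trapped intermediate (k6 = 22.9 /M/s)

- a doubled species enters its step squared and goes two at a time
- the reaction counts as stopped when no species that holds the substrate changes by six tenths of a point or more over the second half of the time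
- run time (flask): 1.0 min

- why nothing more happens at 1.0 min, or that something still does (it is still moving / all of the substrate has reacted / forward and back rates have come level)
- how much target there is at 1.0 min, in percent of the substrate charged
- how much open intermediate there is at 1.0 min, in percent of the substrate charged

I rank the clocks of this flask from fastest to slowest, taking the last two at the full partner charge of 1.80 mM.

| Process | Half-life | What it leaves |
|---|---|---|
| substrate and open intermediate level out | 0.0516 min | open share 16.9 % of their pool |
| partner gives second intermediate | 0.0713 min | the charge converted |
| target and isomer level out | 0.127 min | target a third of the pair |
| second intermediate pairs | 0.580 min | a falling leftover |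
| the pool couples | 1.94 min | target plus isomer |

The partner clock is short against the time, so I treat the partner as converted at once. Coupling is slower than pairing, so I ignore what coupling takes, and second-order decay from the charge leaves 0.661 mM at 1.0 min. The time integral of that leftover, times the coupling constant and the open share, gives an exponent. One minus its negative exponential is 18.7 %, the coupled share, the part of the substrate gone to target plus isomer. The rest of the pool then holds 13.8 % as open intermediate, the equilibrium third gives target 6.04 %, and with that leftover still standing I expect the flask to be moving.

The forecast says it is still moving, with target 6.1 % (5.2 % to 7 %) and open intermediate 13.4 % (12.6 % to 14.2 %), on the ground that “coupling is slow, so only about 15% of the substrate has reached target plus isomer”. We part on that pair, where I have 18.7 %, and on target's part of it, where I take the equilibrium third and the forecast goes somewhat above it.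

In the simulation of this flask it is still moving, with target 6.23 % and open intermediate 13.4 % at 1.0 min.

In this flask target plus isomer stands at 14.9 %, less than my coupled share, and the leftover at 0.604 mM against my 0.661 mM, while target is 41.9 % of the pair, more than my third, so my target lands near the simulated one through two differences that offset. In this flask at 0.0714 min open intermediate falls back 9.6 times faster than it goes on.

In the neighbour flask with 3.60 equiv of partner, the same reckoning from 7.20 mM gives a leftover of 0.912 mM and a coupled share of 34.8 %, hence open intermediate 11.0 %. The simulation of that flask gives a leftover of 0.964 mM, target plus isomer 28.6 %, target 11.3 % and open intermediate 11.0 %.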